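Ring A of the target bears oxygen on five adjacent carbons (C5, C6, C7, C8, C8a); C4a is its only carbon without one. The route disconnects ring A at C4a–C8a and builds it from dimethyl squarate: a 4-(benzyloxy)-4-(1-ethoxyvinyl)-2,3-dimethoxycyclobutenone, on heating, should open to a dienylketene and close again to a phenol in one operation, so that O1 arrives free, O5 as ethyl ether, O6 as benzyl ether and O7/O8 as the methyl ethers of the target. Ring C is then annulated across the free phenol and the single ring hydrogen at C4a with an isovanillin-derived aryl propiolate, and one BCl3 treatment unmasks O5, O6 and O3′.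

Key step: step 3

Remark 1: the carbinol oxygen of the cyclobutenone (future O6) is carried as a benzyl ether; an acetal there would not survive the acidic acylating medium of the ring C closure, whereas a benzyl ether does and later leaves together with the O3′ benzyl ether.
Remark 2: the aryloxyacrylates are drawn as Z isomers (anti addition); it is assumed that any E isomer converges on the same flavone, because the acylium ion of step 9 can rotate about its C2–C3 bond.

Step 1
Reactants: 1 ethyl vinyl ether; 2 dimethyl squarate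
Product: 5 rac-4-(1-ethoxyvinyl)-4-hydroxy-2,3-dimethoxycyclobut-2-en-1-one, via 1-ethoxyvinyllithium 3 (not isolated), via lithium cyclobutenolate 4 (not isolated)
Conditions: t-BuLi, THF, −78 to 0 °C; then 2, THF, −78 °C; sat. aq. NH4Cl, −78 °C to rt
Reagents that add atoms: none
Why: α-Lithiation of the vinyl ether gives an acyl-anion equivalent that should add 1,2 to one of the two equivalent ketone carbonyls of the squarate (organolithium carbonyl addition), the new carbinol centre forming as a racemate because no chiral element is present.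

Step 2
Reactants: 5 rac-4-(1-ethoxyvinyl)-4-hydroxy-2,3-dimethoxycyclobut-2-en-1-one
Product: 6 rac-4-(benzyloxy)-4-(1-ethoxyvinyl)-2,3-dimethoxycyclobut-2-en-1-one
Conditions: BnBr, Ag2O, 4 Å MS, MeCN, rt, dark
Reagents that add atoms: benzyl bromide, BrCc1ccccc1
Why: Ag2O-mediated O-alkylation (Purdie-type Williamson etherification) should cap the tertiary cyclobutenol under nearly neutral conditions that spare the enol ether and the strained ring, leaving the stereocentre untouched.

Step 3
Reactants: 6 rac-4-(benzyloxy)-4-(1-ethoxyvinyl)-2,3-dimethoxycyclobut-2-en-1-one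
Product: 9 4-(benzyloxy)-5-ethoxy-2,3-dimethoxyphenol, via (3Z)-dienylketene 7 (not isolated), via cyclohexa-2,4-dienone tautomer 8 (not isolated)
Conditions: toluene (degassed, dilute), 110 °C, Ar
Reagents that add atoms: none
Why: Heating should open the cyclobutenone by a thermal four-electron conrotatory electrocyclic reaction to the (3Z)-dienylketene 7, in which the ketene carbon (future C8a) and the vinyl CH2 (future C4a) lie on the same side of the central double bond. A six-electron disrotatory electrocyclization then forms the C4a–C8a bond and closes ring A as cyclohexa-2,4-dienone 8, which enolises irreversibly to the aromatic phenol 9. The closest known reaction type is the Moore rearrangement of squarate-derived 4-alkenyl-4-alkoxycyclobutenones to hydroquinone monoethers. No stereocentre is formed, and the single one of racemic 6 is lost on ring opening. The selectivity needed is torquoselectivity in the ring opening: the benzyloxy donor on the carbinol carbon rotates outward, which turns the 1-ethoxyvinyl group inward, the only geometry that can cyclise. Positional selectivity is not required, since the order O8a (former C=O), O8 and O7 (squarate methoxy carbons), O6 (carbinol) and O5 (enol ether) is already written into 6.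

Step 4
Reactants: 10 isovanillin
Product: 11 3-(benzyloxy)-4-methoxybenzaldehyde
Conditions: BnBr, K2CO3, DMF, rt
Reagents that add atoms: benzyl bromide, BrCc1ccccc1
Why: Williamson etherification of the only phenol should proceed cleanly and protects O3′ against the later phenoxide addition.

Step 5
Reactants: 11 3-(benzyloxy)-4-methoxybenzaldehyde
Product: 12 2-(benzyloxy)-4-(2,2-dibromoethenyl)-1-methoxybenzene
Conditions: CBr4, PPh3, CH2Cl2, 0 °C
Reagents that add atoms: carbon tetrabromide, BrC(Br)(Br)Br
Why: Corey–Fuchs (Ramirez) dibromoolefination, a Wittig-type reaction of the ylide formed in the flask, is reliable for electron-rich benzaldehydes.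

Step 6
Reactants: 12 2-(benzyloxy)-4-(2,2-dibromoethenyl)-1-methoxybenzene
Product: 14 methyl 3-[3-(benzyloxy)-4-methoxyphenyl]prop-2-ynoate, via lithium arylacetylide 13 (not isolated)
Conditions: n-BuLi (2.1 equiv), THF, −78 °C; then ClCO2Me, −78 °C to rt
Reagents that add atoms: methyl chloroformate, COC(Cl)=O
Why: Second stage of the Corey–Fuchs alkyne synthesis (Li–Br exchange, loss of LiBr with 1,2-hydrogen shift, deprotonation) should give the acetylide, which is C-acylated by the chloroformate.

Step 7
Reactants: 9 4-(benzyloxy)-5-ethoxy-2,3-dimethoxyphenol; 14 methyl 3-[3-(benzyloxy)-4-methoxyphenyl]prop-2-ynoate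
Product: 15 methyl (2Z)-3-[4-(benzyloxy)-5-ethoxy-2,3-dimethoxyphenoxy]-3-[3-(benzyloxy)-4-methoxyphenyl]prop-2-enoate
Conditions: Cs2CO3 (0.5 equiv), DMF (degassed), 60 °C
Reagents that add atoms: none
Why: Base-catalysed oxa-Michael addition of the only free phenoxide to the ynoate (Ruhemann-type aryloxycinnamate formation) should place O1 on the future C2, anti addition favouring the Z alkene.

Step 8
Reactants: 15 methyl (2Z)-3-[4-(benzyloxy)-5-ethoxy-2,3-dimethoxyphenoxy]-3-[3-(benzyloxy)-4-methoxyphenyl]prop-2-enoate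
Product: 17 (2Z)-3-[4-(benzyloxy)-5-ethoxy-2,3-dimethoxyphenoxy]-3-[3-(benzyloxy)-4-methoxyphenyl]prop-2-enoic acid, via lithium carboxylate 16 (not isolated)
Conditions: LiOH·H2O, THF–MeOH–H2O, rt to 40 °C; then 1 M HCl, 0 °C, to pH 3
Reagents that add atoms: lithium hydroxide, [Li+].[OH-]
Why: Saponification of the methyl ester should leave the benzyl, ethyl and methyl ethers and the aryl vinyl ether untouched, and cold, brief acidification frees the acid.

Step 9
Reactants: 17 (2Z)-3-[4-(benzyloxy)-5-ethoxy-2,3-dimethoxyphenoxy]-3-[3-(benzyloxy)-4-methoxyphenyl]prop-2-enoic acid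
Product: 19 6-(benzyloxy)-2-[3-(benzyloxy)-4-methoxyphenyl]-5-ethoxy-7,8-dimethoxy-4H-chromen-4-one, via mixed trifluoroacetic anhydride 18 (not isolated)
Conditions: TFAA, CH2Cl2, 0 °C to rt
Reagents that add atoms: none
Why: Intramolecular Friedel–Crafts acylation through the mixed anhydride should close ring C at C4a, the only unsubstituted carbon of ring A and one activated by the ortho ethoxy and para methoxy groups, under conditions that benzyl ethers tolerate.

Step 10
Reactants: 19 6-(benzyloxy)-2-[3-(benzyloxy)-4-methoxyphenyl]-5-ethoxy-7,8-dimethoxy-4H-chromen-4-one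
Product: 20 5,6-dihydroxy-2-(3-hydroxy-4-methoxyphenyl)-7,8-dimethoxy-4H-chromen-4-one (5,6,3'-trihydroxy-7,8,4'-trimethoxyflavone)
Conditions: BCl3, C6HMe5, CH2Cl2, −78 °C to rt; then H2O
Reagents that add atoms: none
Why: Lewis-acid ether cleavage by BCl3 should remove both benzyl groups (cation trapped by pentamethylbenzene) and, through the six-membered chelate between O5 and the C4 carbonyl, the peri ethyl group, while the unchelated methyl ethers at C7, C8 and C4′ react far more slowly.

Compound list
1 | ethyl vinyl ether | C=COCC | starting material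
2 | dimethyl squarate (3,4-dimethoxycyclobut-3-ene-1,2-dione) | COC1=C(OC)C(=O)C1=O | starting material
3 | 1-ethoxyvinyllithium | [Li]C(=C)OCC | intermediate (not isolated)
4 | lithium 1-(1-ethoxyvinyl)-2,3-dimethoxy-4-oxocyclobut-2-en-1-olate (racemic) | [Li+].[O-]C1(C(=C)OCC)C(OC)=C(OC)C1=O | intermediate (not isolated)
5 | rac-4-(1-ethoxyvinyl)-4-hydroxy-2,3-dimethoxycyclobut-2-en-1-one | CCOC(=C)C1(O)C(OC)=C(OC)C1=O | intermediate
6 | rac-4-(benzyloxy)-4-(1-ethoxyvinyl)-2,3-dimethoxycyclobut-2-en-1-one | CCOC(=C)C1(OCc2ccccc2)C(OC)=C(OC)C1=O | intermediate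
7 | (3Z)-4-(benzyloxy)-5-ethoxy-2,3-dimethoxyhexa-1,3,5-trien-1-one (dienylketene) | O=C=C(OC)/C(OC)=C(/OCc1ccccc1)C(=C)OCC | intermediate (not isolated)
8 | 4-(benzyloxy)-5-ethoxy-2,3-dimethoxycyclohexa-2,4-dien-1-one | CCOC1=C(OCc2ccccc2)C(OC)=C(OC)C(=O)C1 | intermediate (not isolated)
9 | 4-(benzyloxy)-5-ethoxy-2,3-dimethoxyphenol | CCOc1cc(O)c(OC)c(OC)c1OCc1ccccc1 | intermediate
10 | isovanillin (3-hydroxy-4-methoxybenzaldehyde) | COc1ccc(C=O)cc1O | starting material
11 | 3-(benzyloxy)-4-methoxybenzaldehyde | COc1ccc(C=O)cc1OCc1ccccc1 | intermediate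
12 | 2-(benzyloxy)-4-(2,2-dibromoethenyl)-1-methoxybenzene | COc1ccc(C=C(Br)Br)cc1OCc1ccccc1 | intermediate
13 | lithium [3-(benzyloxy)-4-methoxyphenyl]acetylide | [Li]C#Cc1ccc(OC)c(OCc2ccccc2)c1 | intermediate (not isolated)
14 | methyl 3-[3-(benzyloxy)-4-methoxyphenyl]prop-2-ynoate | COC(=O)C#Cc1ccc(OC)c(OCc2ccccc2)c1 | intermediate
15 | methyl (2Z)-3-[4-(benzyloxy)-5-ethoxy-2,3-dimethoxyphenoxy]-3-[3-(benzyloxy)-4-methoxyphenyl]prop-2-enoate | COC(=O)/C=C(\Oc1cc(OCC)c(OCc2ccccc2)c(OC)c1OC)c1ccc(OC)c(OCc2ccccc2)c1 | intermediate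
16 | lithium (2Z)-3-[4-(benzyloxy)-5-ethoxy-2,3-dimethoxyphenoxy]-3-[3-(benzyloxy)-4-methoxyphenyl]prop-2-enoate | [Li+].[O-]C(=O)/C=C(\Oc1cc(OCC)c(OCc2ccccc2)c(OC)c1OC)c1ccc(OC)c(OCc2ccccc2)c1 | intermediate (not isolated)
17 | (2Z)-3-[4-(benzyloxy)-5-ethoxy-2,3-dimethoxyphenoxy]-3-[3-(benzyloxy)-4-methoxyphenyl]prop-2-enoic acid | OC(=O)/C=C(\Oc1cc(OCC)c(OCc2ccccc2)c(OC)c1OC)c1ccc(OC)c(OCc2ccccc2)c1 | intermediate
18 | (2Z)-3-[4-(benzyloxy)-5-ethoxy-2,3-dimethoxyphenoxy]-3-[3-(benzyloxy)-4-methoxyphenyl]prop-2-enoic trifluoroacetic anhydride | FC(F)(F)C(=O)OC(=O)/C=C(\Oc1cc(OCC)c(OCc2ccccc2)c(OC)c1OC)c1ccc(OC)c(OCc2ccccc2)c1 | intermediate (not isolated)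
19 | 6-(benzyloxy)-2-[3-(benzyloxy)-4-methoxyphenyl]-5-ethoxy-7,8-dimethoxy-4H-chromen-4-one | CCOc1c(OCc2ccccc2)c(OC)c(OC)c2oc(-c3ccc(OC)c(OCc4ccccc4)c3)cc(=O)c12 | intermediate
20 | 5,6,3'-trihydroxy-7,8,4'-trimethoxyflavone | COc1ccc(-c2cc(=O)c3c(O)c(O)c(OC)c(OC)c3o2)cc1O | target

Total step count: 10.
Longest linear sequence: 7 steps (1, 2, 3, 7, 8, 9, 10 from dimethyl squarate; the isovanillin branch 4, 5, 6, 7, 8, 9, 10 is equally long).

Steps most likely to fail

Step 3. The ketene may be intercepted (by traces of water or by dimerisation) before it closes, the enol ether may be hydrolysed on hot surfaces before ring opening, or the electron-rich phenol may be oxidised by air during isolation. The fallback sets out from 5 and comes back at 15. The ring expansion is run on the uncapped carbinol 5 (degassed toluene or p-xylene, 110–140 °C), the most widely used form of this rearrangement, which should give 5-ethoxy-2,3-dimethoxybenzene-1,4-diol F1. The two hydroxyls are then told apart by sterics: with one equivalent of propiolate 14 and Cs2CO3 in degassed DMF, the hydroxyl flanked by a ring hydrogen (future O1) should add first to give methyl (2Z)-3-[3-(benzyloxy)-4-methoxyphenyl]-3-(5-ethoxy-4-hydroxy-2,3-dimethoxyphenoxy)prop-2-enoate F2. BnBr and K2CO3 in DMF then etherify the remaining hindered hydroxyl to give 15. This detour also makes step 2 unnecessary, should etherification of the hindered carbinol prove the weaker link.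

Step 9. The mixed anhydride may be too weak an electrophile under conditions mild enough for the benzyl ethers, the acylium ion may close onto ring B instead (indenone formation from the E geometry), or the aryl vinyl ether may be cleaved by the acid set free. The fallback sets out from 9, uses acetylide 13, and comes back at 19, with no acid at any stage. Ortho-formylation of 9 at its only free ring position (MgCl2, Et3N, paraformaldehyde, MeCN, reflux) should give 3-(benzyloxy)-2-ethoxy-6-hydroxy-4,5-dimethoxybenzaldehyde F3. Addition of acetylide 13 (2.2 equiv, generated as in step 6, THF, −78 °C) gives rac-1-[3-(benzyloxy)-2-ethoxy-6-hydroxy-4,5-dimethoxyphenyl]-3-[3-(benzyloxy)-4-methoxyphenyl]prop-2-yn-1-ol F4. MnO2 in CH2Cl2 oxidises it to 1-[3-(benzyloxy)-2-ethoxy-6-hydroxy-4,5-dimethoxyphenyl]-3-[3-(benzyloxy)-4-methoxyphenyl]prop-2-yn-1-one F5. Et2NH in EtOH then closes ring C by 6-endo oxa-Michael addition of the phenol to the ynone, giving 19.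

Step 10. Dealkylation at the O5 ethyl group may stay incomplete at temperatures that are safe for the rest, or it may run on into the methyl ethers next to the newly boron-bound phenoxides (O7, O4′). The fallback sets out from 19 and comes back at 20, separating the two kinds of cleavage. Hydrogenolysis (H2, 1 atm, Pd/C, EtOAc–THF) removes both benzyl groups to give 5-ethoxy-6-hydroxy-2-(3-hydroxy-4-methoxyphenyl)-7,8-dimethoxy-4H-chromen-4-one F6. AlCl3 in MeCN (rt to 50 °C; then dilute HCl) then removes only the chelated O5 ethyl group to give 20.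

Further compounds
F1 | step 3 | 5-ethoxy-2,3-dimethoxybenzene-1,4-diol | CCOc1cc(O)c(OC)c(OC)c1O
F2 | step 3 | methyl (2Z)-3-[3-(benzyloxy)-4-methoxyphenyl]-3-(5-ethoxy-4-hydroxy-2,3-dimethoxyphenoxy)prop-2-enoate | COC(=O)/C=C(\Oc1cc(OCC)c(O)c(OC)c1OC)c1ccc(OC)c(OCc2ccccc2)c1
F3 | step 9 | 3-(benzyloxy)-2-ethoxy-6-hydroxy-4,5-dimethoxybenzaldehyde | CCOc1c(C=O)c(O)c(OC)c(OC)c1OCc1ccccc1
F4 | step 9 | rac-1-[3-(benzyloxy)-2-ethoxy-6-hydroxy-4,5-dimethoxyphenyl]-3-[3-(benzyloxy)-4-methoxyphenyl]prop-2-yn-1-ol | CCOc1c(C(O)C#Cc2ccc(OC)c(OCc3ccccc3)c2)c(O)c(OC)c(OC)c1OCc1ccccc1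
F5 | step 9 | 1-[3-(benzyloxy)-2-ethoxy-6-hydroxy-4,5-dimethoxyphenyl]-3-[3-(benzyloxy)-4-methoxyphenyl]prop-2-yn-1-one | CCOc1c(C(=O)C#Cc2ccc(OC)c(OCc3ccccc3)c2)c(O)c(OC)c(OC)c1OCc1ccccc1
F6 | step 10 | 5-ethoxy-6-hydroxy-2-(3-hydroxy-4-methoxyphenyl)-7,8-dimethoxy-4H-chromen-4-one | CCOc1c(O)c(OC)c(OC)c2oc(-c3ccc(OC)c(O)c3)cc(=O)c12
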